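If intermediate A is the form that meets partner, while it also stands as intermediate B and intermediate C, then we should carry the rate of partner against the whole pool of the three, not against intermediate A.

in all of them: substrate 0.80 M
- alpha: partner 0.700 equiv; time 2.0 h; everything together in a closed stirred flask, run for 2.0 h
- delta: partner 0.700 equiv; one stirred flow tank at steady state, fed with the mixture as stated, mean residence time 2.0 h
- gamma: partner 0.700 equiv; one stirred flow tank at steady state, fed with the mixture as stated, mean residence time 6.00 h
- epsilon: partner 0.700 equiv (fed, over 1.60 h); time 2.0 h; a stirred flask in which partner is dosed at a steady rate over 1.60 h without added volume, worked up at 2.0 h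

    substrate → intermediate A (k1 = 0.0013 /s)
    partner + intermediate A → product (k2 = 0.0061 /M/s)
    intermediate A ⇌ intermediate B (K3 = 0.71, k3 = 0.016 /s)
    intermediate A ⇌ intermediate C (K4 = 1.9, k4 = 0.0016 /s)
    intermediate B ⇌ intermediate D (K5 = 1.6, k5 = 1.1 × 10⁻⁴ /s)
    intermediate D ⇌ intermediate E (K6 = 0.38, k6 = 0.0065 /s)
    substrate ⇌ dormant form (K7 = 1.5, k7 = 9.9 × 10⁻⁴ /s)

* order of the set-ups by the amount of product at the outlet or at the end, in percent of the substrate put in, highest first (alpha / delta / gamma / epsilon)
* amount of product at the outlet or at the end, in percent of the substrate put in, alpha
* amount of product at the outlet or at the end, in percent of the substrate put in, delta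
* amount of product at the outlet or at the end, in percent of the substrate put in, gamma
* amount of product at the outlet or at the end, in percent of the substrate put in, epsilon

How far can product go? Partner, charged at 0.560 M against 0.80 M substrate, is the limiting reagent, so the ceiling is 70.0% of the substrate, and the excess of substrate over partner is 0.240 M.

Does the pool behave as one thing? The exchange half-lives, forward steps alone, are 0.72 min to intermediate B and 0.12 h to intermediate C, while capture of intermediate A in alpha, with partner as charged, has a half-life of 0.056 h, so the exchange with intermediate B is faster than that capture but the exchange with intermediate C is slower. We still hold the pool at equilibrium with intermediate A as a share 0.277 of it, as an approximation that is not earned while partner stands near its charge, and the figures below carry that error. Product then forms at the pool constant 6.08 /M/h times [pool] times [partner]. The leak towards intermediate D, 0.0779 /h, is far less than the pseudo-first-order capture at charged partner, 3.40 /h, so we drop it.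

When does the pool fill? Substrate and dormant form together last 0.534 h on average, less than the run, so we replace the arrival curve by its mean and let the whole charge land at that moment.

In alpha, [partner]/[pool] then shrinks to 0.0824, which gives 0.538 M product, or 67.3%.

In a tank, the same mean feeds the pool with F, the charge times residence time over residence time plus mean lifetime, and the balance is [product] = pool constant × residence time × (F − [product]) × (charged partner − [product]). For gamma, F is 0.735 M, and the lower root is 0.501 M, or 62.6%. For delta, with its 2.0 h, F is 0.631 M, and the root is 0.409 M, or 51.1%.

For epsilon we let partner land at its mean dosing time, 0.800 h, which gives 0.527 M, and we take this as an upper mark: 65.9%. So alpha stands above gamma and gamma above delta, while epsilon stays placed by a bound alone.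

The forecast gave alpha > gamma > epsilon > delta, with 65%, 61.8%, 59% and 51.4% in that order, and held that “dosing loses some by starving partner early”.

The simulation gives alpha > gamma > epsilon > delta: alpha 65.4%, gamma 61.7%, epsilon 58.3%, delta 51.4%.

At the simulated outlet of gamma, partner stands at 0.0664 M, so the pool constant gives capture at 0.404 /h against an outflow of 0.167 /h, while in delta the pair is 0.905 /h against 0.500 /h. At the end of alpha, partner stands at 0.0368 M, capture has fallen to 0.224 /h, and alpha left to 20.0 h stands at 70.0%.

(The constants used here are those of an exercise; what happens was integrated by code.)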